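The constants of the steps were hidden, so I went on the charges and the two earlier runs.

| flask | starting material | coupling partner | capture agent | free catalyst | temperature | remark | time |
|---|---|---|---|---|---|---|---|
| midnight | 10 mM | 3 equiv | 1 mM | 0.65 mol% | 70 °C | run made earlier |  |
| winter | 10 mM | 3 equiv | 1 mM | 0.98 mol% | 92 °C | run made earlier |  |
| theta | 10 mM | 3.00 equiv | 1.00 mM | 1.3 mol% |  | at 60 °C until 12 h, from then on at 100 °C | 40 h |
| zeta | 10 mM | 3.00 equiv | 1.00 mM | 1.3 mol% | 60 °C |  | 40 h |
| eta | 10 mM | 3.00 equiv | 1.00 mM | 1.3 mol% | 100 °C |  | 40 h |
| beta | 10 mM | 3.00 equiv | 1.00 mM | 1.3 mol% | 80 °C |  | 40 h |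

| run | time / h | product / % | starting material / % |
|---|---|---|---|
| midnight | 2.00 | 0.3 | 99.6 |
| midnight | 4.00 | 0.4 | 98.6 |
| midnight | 6.00 | 0.9 | 98.7 |
| midnight | 10.0 | 0.6 | 98.1 |
| midnight | 12.0 | 0.9 | 98.2 |
| midnight | 15.0 | 1.7 | 98.2 |
| winter | 0.417 | 0 | 98.5 |
| winter | 0.667 | 0.7 | 98.4 |
| winter | 0.833 | 0.3 | 97.5 |
| winter | 1.33 | 1.2 | 97.8 |
| winter | 2.00 | 2.5 | 96.7 |
| winter | 3.00 | 2.9 | 96.0 |
| winter | 5.00 | 5.3 | 93.5 |

(scatter of a reading: 0.3 percentage points)

- the analysis behind the earlier runs scatters by 0.3 percentage points, standard deviation
- steps thought possible: starting material + free catalyst -> catalyst intermediate A; coupling partner + catalyst intermediate A -> catalyst intermediate B; catalyst intermediate B <-> free catalyst + product; catalyst intermediate B + capture agent -> trapped intermediate; 2 free catalyst -> spent catalyst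

1. the flask with the highest amount of product, in percent of the starting material charged ("all alike" if they lie within 1.5 percentage points) (theta / zeta / eta / beta / all alike)
2. final product, as a percentage of the starting material charged, in theta
3. final product, as a percentage of the starting material charged, in zeta
4. final product, as a percentage of the starting material charged, in eta
5. final product, as a percentage of the starting material charged, in beta

I kept a ledger of the starting material, the limiting reagent, with 3.00 equiv of coupling partner against it. Each part charged stands as free starting material, as product, or bound on the catalyst. The bound entry is small: at the last winter reading, 93.5% and 5.3% leave 1.20% unaccounted for, against a loading of 0.98 mol% and a scatter of 0.3 percentage points per reading.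

So the product entry needs the number, and as the zero of my scale I took a flask in which no catalyst is lost. Product over loading over time, at the last reading of each run, gave 0.174 h⁻¹ at 70 °C in midnight and 1.08 h⁻¹ at 92 °C in winter, and both carry the scatter of those readings. I carried that ratio evenly per degree down to 60 °C and got 0.0761 h⁻¹. This is the free-running rate: turnovers per hour of a catalyst still at work.

For zeta, 1.3 mol% of catalyst over 40 h then puts 3.96% into product, the bound entry takes 1.3 mol%, and 94.7% stays free, so the books close. The same reckoning at 100 °C for eta gives 2.10 h⁻¹ and 109%, more than the charge, so there the books do not close. Moreover, the capture agent at 1.00 mM was charged in larger amount than the catalyst at 0.130 mM.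

The forecast named eta as highest, with 52% for theta, 2.8% for zeta, 62% for eta and 16% for beta, reasoning that “trapping could cap the hot runs”. Its zeta stands below my line, and its eta far below.

The flasks gave 42.6% in theta, 3.14% in zeta, 53.1% in eta and 16.3% in beta, so eta came highest.

    starting material + free catalyst → catalyst intermediate A (k = 12.0 M⁻¹ s⁻¹, Ea = 51.0 kJ mol⁻¹)
    coupling partner + catalyst intermediate A → catalyst intermediate B (k = 0.0450 M⁻¹ s⁻¹, Ea = 61.0 kJ mol⁻¹)
    catalyst intermediate B ⇌ free catalyst + product (K = 0.0190 M, k = 0.00120 s⁻¹, Ea = 100 kJ mol⁻¹, ΔH = −30.0 kJ mol⁻¹)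
    catalyst intermediate B + capture agent → trapped intermediate (k = 0.0250 M⁻¹ s⁻¹, Ea = 54.0 kJ mol⁻¹)
    2 free catalyst → spent catalyst (k = 0.0530 M⁻¹ s⁻¹, Ea = 87.0 kJ mol⁻¹)
    (constants at 100 °C)

Against the free-running rate, zeta reached 79.3% of its line and eta 48.6%, and the forecast's eta stood 8.9 points above the result. In zeta, catalyst intermediate B gave product while it held 58.7% of the catalyst at 40.0 h, with the trapped intermediate at 29.2%. In eta, the same release ran on while the trapped intermediate grew to 80.8% of the catalyst by 40.0 h, with 9.10% as catalyst intermediate B and 89.5% of the capture agent still free.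

For zeta read at 6.0 d, the free-running rate gives 14.2% of product. The computed flask holds 7.84%, which is 55.0% of that line, with the trapped intermediate at 71.0% of the catalyst.

The data were computed with made-up constants, and the scatter is random.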